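The decalin is cut at C9–C10 (ring B). As drawn, the target is a cis-fused labdane with H-5, C-20 and the C-19 ester on one face, so the C-19 carboxyl on C4 and C10 of ring A can be joined in a bridged γ-lactone. In the key step this temporary ring is the leaving group: Lewis-acid opening with backside attack of a tethered allylsilane makes C9–C10 with inversion, closes ring B cis-fused, sets C9 and C10, creates the C8=C17 methylene and frees the C-19 acid. The precursor is a 6-oxabicyclo[3.2.1]octan-7-one (ring A plus lactone) carrying the silylmethyl-alkene side chain on its one-carbon bridge.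

Key step: step 9

Remark: the SMILES is read literally; it shows H-5 cis to C-20 and C-19 (5β-H, cis-decalin), not the trans fusion of the common labdanes, and the route is built for that configuration. Labdane numbering (C1–C20) is used for all intermediates.

Step 1
Reactants: 1 5-iodopent-1-yne; 2 bromoethene (vinyl bromide)
Product: 4 (3E)-7-iodo-4-methylhepta-1,3-diene, via alkenylalane 3 (not isolated)
Conditions: AlMe3 (2 equiv), Cp2ZrCl2 (0.2 equiv), CH2Cl2, 0 °C to rt; then 2 (in THF), Pd(PPh3)4 (5 mol %), rt
Reagents that add atoms: trimethylaluminium, C[Al](C)C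
Why: Zirconium-catalysed carboalumination adds Me–Al syn and regioselectively to the terminal alkyne, and Negishi coupling of the alkenylalane with zerovalent palladium proceeds with retention, so the trisubstituted alkene is E (C20 methyl cis to the vinyl group).

Step 2
Reactants: 4 (3E)-7-iodo-4-methylhepta-1,3-diene; 5 methyl propanoate
Product: 6 methyl (6E)-2,6-dimethylnona-6,8-dienoate (2RS)
Conditions: LiN(iPr)2, THF, −78 °C; then 4, DMPU, −78 °C to rt
Reagents that add atoms: none
Why: SN2 alkylation of the lithium ester enolate by the primary iodide; the C2 centre may be racemic because it is enolized again in step 4.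

Step 3
Reactants: 6 methyl (6E)-2,6-dimethylnona-6,8-dienoate
Product: 7 methyl 5-[(2R,3R)-3-ethenyl-2-methyloxiran-2-yl]-2-methylpentanoate (2RS)
Conditions: D-fructose-derived Shi ketone (0.3 equiv), KHSO5 (Oxone triple salt), K2CO3, Bu4NHSO4, MeCN/dimethoxymethane/aqueous buffer pH 10.5, 0 °C
Reagents that add atoms: potassium peroxymonosulfate, [K+].[O-]S(=O)(=O)OO
Why: Shi asymmetric epoxidation by the chiral dioxirane should attack only the electron-rich trisubstituted alkene of the diene and, through the spiro transition state, give the (R,R)-vinyl epoxide, which is the source of absolute configuration for the whole ring system.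

Step 4
Reactants: 7 methyl 5-[(2R,3R)-3-ethenyl-2-methyloxiran-2-yl]-2-methylpentanoate
Product: 9 (1S,5R,8R)-8-ethenyl-1,5-dimethyl-6-oxabicyclo[3.2.1]octan-7-one, via cyclohexyl alkoxide 8 (not isolated)
Conditions: KN(SiMe3)2 (1.3 equiv), toluene/THF, −78 °C to 0 °C; then H2O
Reagents that add atoms: none
Why: In an epoxide-opening cyclization of the Stork type the ester enolate attacks the allylic epoxide carbon C5 (the other epoxide carbon is fully substituted) with inversion to close ring A and make quaternary C4, and the tertiary C10 alkoxide then lactonizes onto the cis ester; E alkene geometry plus anti opening places the vinyl group on the face opposite to the lactone bridge, and only the C4 epimer with ester cis to the alkoxide can close the bridge.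

Step 5
Reactants: 10 methyl (2E)-3,7-dimethylocta-2,6-dienoate (methyl geranate)
Product: 11 methyl (2E)-3-methyl-6-oxohex-2-enoate
Conditions: O3 (1 equiv), pyridine, CH2Cl2/MeOH, −78 °C; then Me2S
Reagents that add atoms: ozone, [O-][O+]=O
Why: Ozonolysis is selective for the electron-rich isopropylidene alkene over the electron-poor conjugated enoate, whose E geometry is kept.

Step 6
Reactants: 11 methyl (2E)-3-methyl-6-oxohex-2-enoate
Product: 12 methyl (2E)-7,7-dibromo-3-methylhepta-2,6-dienoate
Conditions: CBr4, PPh3, CH2Cl2, 0 °C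
Reagents that add atoms: carbon tetrabromide, BrC(Br)(Br)Br
Why: Ramirez dibromo-olefination of the aldehyde (first stage of the Corey–Fuchs sequence) with the ylide formed from PPh3 and CBr4.

Step 7
Reactants: 12 methyl (2E)-7,7-dibromo-3-methylhepta-2,6-dienoate
Product: 13 methyl (2E,6Z)-7-bromo-3-methyl-8-(trimethylsilyl)octa-2,6-dienoate
Conditions: Me3SiCH2MgCl, ZnCl2, THF, 0 °C; then 12, PdCl2(DPEphos) (5 mol %), THF, rt
Reagents that add atoms: (trimethylsilyl)methylmagnesium chloride, C[Si](C)(C)C[Mg]Cl
Why: Trans-selective Negishi monoalkylation of a 1,1-dibromoalkene: oxidative addition occurs at the less hindered C–Br bond trans to the chain, so the silylmethyl group ends trans and the remaining bromine cis to the C11 chain, the alkene geometry that later controls C9.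

Step 8
Reactants: 9 (1S,5R,8R)-8-ethenyl-1,5-dimethyl-6-oxabicyclo[3.2.1]octan-7-one; 13 methyl (2E,6Z)-7-bromo-3-methyl-8-(trimethylsilyl)octa-2,6-dienoate
Product: 15 methyl (2E,6E)-9-[(1S,5R,8R)-1,5-dimethyl-7-oxo-6-oxabicyclo[3.2.1]octan-8-yl]-3-methyl-7-[(trimethylsilyl)methyl]nona-2,6-dienoate, via alkylborane 14 (not isolated)
Conditions: 9-BBN, THF, 0 °C to rt; then 13, Pd(dppf)Cl2 (5 mol %), AsPh3, Cs2CO3, DMF/H2O, rt
Reagents that add atoms: none
Why: Anti-Markovnikov hydroboration of the vinyl group followed by B-alkyl Suzuki–Miyaura coupling, which proceeds with retention at the alkenyl bromide so that the new C7–C8 bond is cis to the C11 chain.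

Step 9
Reactants: 15 methyl (2E,6E)-9-[(1S,5R,8R)-1,5-dimethyl-7-oxo-6-oxabicyclo[3.2.1]octan-8-yl]-3-methyl-7-[(trimethylsilyl)methyl]nona-2,6-dienoate
Product: 16 (1S,4aR,5S,8aS)-5-[(3E)-5-methoxy-3-methyl-5-oxopent-3-en-1-yl]-1,4a-dimethyl-6-methylidenedecahydronaphthalene-1-carboxylic acid
Conditions: EtAlCl2 (3 equiv), CH2Cl2, −78 °C to −20 °C; then 1 M HCl
Reagents that add atoms: none
Why: EtAlCl2 binds the lactone carbonyl and polarizes the tertiary alkyl–oxygen bond C10–O; the allylsilane, held under C10 by the axial C5–C6 tether on the face opposite to the lactone bridge, attacks C10 with its γ-carbon C9 as the aluminium carboxylate leaves, and loss of the silyl group from the β-silyl cation places the double bond at C8=C17 only. The closest known reaction types are the Hosomi–Sakurai alkylation of tertiary carbocations (allylsilane-terminated cation–olefin cyclization), the Lewis-acid alkyl–oxygen cleavage of tertiary γ-lactones used in Friedel–Crafts alkylations, and the olefin-assisted opening of cyclopropyl ketones. Ring B closes in a 6-exo-tet mode at C10 (the departing oxygen lies outside the new ring) and 6-endo-trig with respect to the C8=C9 alkene. C10 is set by inversion: the carboxylate stays tethered to C4 over the β face, so C9 enters from the α face and C20 ends β, cis to H5 and to C19, which is the cis ring fusion; C9 is set by a chair-like transition state in which the alkene geometry (C7 cis to C11) puts the C11 chain pseudo-axial on the convex face, cis to C20 (9α-H). The step needs displacement to outrun ring flip, 1,2-shift or proton loss of a free cation and protodesilylation; the pre-organized backside trajectory in the rigid bicycle, the proton-scavenging alkylaluminium reagent and the low temperature should secure this, and the enoate is inert because it can neither ionize nor act as a nucleophile.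

Step 10
Reactants: 16 (1S,4aR,5S,8aS)-5-[(3E)-5-methoxy-3-methyl-5-oxopent-3-en-1-yl]-1,4a-dimethyl-6-methylidenedecahydronaphthalene-1-carboxylic acid
Product: 17 (1S,4aR,5S,8aS)-5-[(3E)-5-hydroxy-3-methylpent-3-en-1-yl]-1,4a-dimethyl-6-methylidenedecahydronaphthalene-1-carboxylic acid
Conditions: iBu2AlH (3.5 equiv), CH2Cl2, −78 °C; then aqueous potassium sodium tartrate
Reagents that add atoms: none
Why: 1,2-Reduction of the enoate to the allylic alcohol by the aluminium hydride, while the hindered C19 acid is protected in the flask as its aluminium carboxylate, which is not reduced at −78 °C.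

Step 11
Reactants: 17 (1S,4aR,5S,8aS)-5-[(3E)-5-hydroxy-3-methylpent-3-en-1-yl]-1,4a-dimethyl-6-methylidenedecahydronaphthalene-1-carboxylic acid
Product: 18 methyl (1S,4aR,5S,8aS)-5-[(3E)-5-hydroxy-3-methylpent-3-en-1-yl]-1,4a-dimethyl-6-methylidenedecahydronaphthalene-1-carboxylate
Conditions: MeI, K2CO3, DMF, rt
Reagents that add atoms: iodomethane, CI
Why: SN2 O-methylation of the carboxylate, the usual way to esterify a hindered quaternary acid; the allylic alcohol is not alkylated under these conditions.

Step 12
Reactants: 18 methyl (1S,4aR,5S,8aS)-5-[(3E)-5-hydroxy-3-methylpent-3-en-1-yl]-1,4a-dimethyl-6-methylidenedecahydronaphthalene-1-carboxylate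
Product: 19 methyl (1S,4aR,5S,8aS)-5-{2-[(2R,3R)-3-(hydroxymethyl)-2-methyloxiran-2-yl]ethyl}-1,4a-dimethyl-6-methylidenedecahydronaphthalene-1-carboxylate (target)
Conditions: Ti(OiPr)4 (10 mol %), D-(−)-diethyl tartrate (12 mol %), t-BuOOH, 4 Å molecular sieves, CH2Cl2, −20 °C
Reagents that add atoms: tert-butyl hydroperoxide, CC(C)(C)OO
Why: Katsuki–Sharpless asymmetric epoxidation: the titanium tartrate complex epoxidizes only the allylic alcohol (the 8(17)-methylene is untouched), and D-(−)-tartrate should give the (13R,14R)-epoxide from the E-allylic alcohol under reagent control.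

Compound list
1 | 5-iodopent-1-yne | C#CCCCI | starting material
2 | bromoethene (vinyl bromide) | C=CBr | starting material
3 | [(1E)-5-iodo-2-methylpent-1-en-1-yl]dimethylalumane | C[Al](C)/C=C(\C)CCCI | intermediate
4 | (3E)-7-iodo-4-methylhepta-1,3-diene | C=C/C=C(\C)CCCI | intermediate
5 | methyl propanoate | CCC(=O)OC | starting material
6 | methyl (6E)-2,6-dimethylnona-6,8-dienoate (2RS) | COC(=O)C(C)CCC/C(C)=C/C=C | intermediate
7 | methyl 5-[(2R,3R)-3-ethenyl-2-methyloxiran-2-yl]-2-methylpentanoate (2RS) | COC(=O)C(C)CCC[C@@]1(C)O[C@@H]1C=C | intermediate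
8 | potassium alkoxide of methyl (1S,2R,3R)-2-ethenyl-3-hydroxy-1,3-dimethylcyclohexane-1-carboxylate | C=C[C@@H]1[C@@](C)(C(=O)OC)CCC[C@@]1(C)[O-].[K+] | intermediate
9 | (1S,5R,8R)-8-ethenyl-1,5-dimethyl-6-oxabicyclo[3.2.1]octan-7-one | C=C[C@@H]1[C@]2(C)CCC[C@@]1(C)OC2=O | intermediate
10 | methyl (2E)-3,7-dimethylocta-2,6-dienoate (methyl geranate) | COC(=O)/C=C(C)/CCC=C(C)C | starting material
11 | methyl (2E)-3-methyl-6-oxohex-2-enoate | COC(=O)/C=C(C)/CCC=O | intermediate
12 | methyl (2E)-7,7-dibromo-3-methylhepta-2,6-dienoate | COC(=O)/C=C(C)/CCC=C(Br)Br | intermediate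
13 | methyl (2E,6Z)-7-bromo-3-methyl-8-(trimethylsilyl)octa-2,6-dienoate | COC(=O)/C=C(C)/CC/C=C(Br)/C[Si](C)(C)C | intermediate
14 | 9-{2-[(1S,5R,8R)-1,5-dimethyl-7-oxo-6-oxabicyclo[3.2.1]octan-8-yl]ethyl}-9-borabicyclo[3.3.1]nonane | C(C[C@@H]1[C@]2(C)CCC[C@@]1(C)OC2=O)B1C2CCCC1CCC2 | intermediate
15 | methyl (2E,6E)-9-[(1S,5R,8R)-1,5-dimethyl-7-oxo-6-oxabicyclo[3.2.1]octan-8-yl]-3-methyl-7-[(trimethylsilyl)methyl]nona-2,6-dienoate | COC(=O)/C=C(C)/CC/C=C(C[Si](C)(C)C)\CC[C@@H]1[C@]2(C)CCC[C@@]1(C)OC2=O | intermediate
16 | (1S,4aR,5S,8aS)-5-[(3E)-5-methoxy-3-methyl-5-oxopent-3-en-1-yl]-1,4a-dimethyl-6-methylidenedecahydronaphthalene-1-carboxylic acid | C=C1CC[C@H]2[C@](C)(CCC[C@]2(C)C(=O)O)[C@H]1CC/C(C)=C/C(=O)OC | intermediate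
17 | (1S,4aR,5S,8aS)-5-[(3E)-5-hydroxy-3-methylpent-3-en-1-yl]-1,4a-dimethyl-6-methylidenedecahydronaphthalene-1-carboxylic acid | C=C1CC[C@H]2[C@](C)(CCC[C@]2(C)C(=O)O)[C@H]1CC/C(C)=C/CO | intermediate
18 | methyl (1S,4aR,5S,8aS)-5-[(3E)-5-hydroxy-3-methylpent-3-en-1-yl]-1,4a-dimethyl-6-methylidenedecahydronaphthalene-1-carboxylate | C=C1CC[C@H]2[C@](C)(CCC[C@]2(C)C(=O)OC)[C@H]1CC/C(C)=C/CO | intermediate
19 | methyl (1S,4aR,5S,8aS)-5-{2-[(2R,3R)-3-(hydroxymethyl)-2-methyloxiran-2-yl]ethyl}-1,4a-dimethyl-6-methylidenedecahydronaphthalene-1-carboxylate (CNP0175926.1) | C=C1CC[C@H]2[C@](C)(CCC[C@]2(C)C(=O)OC)[C@H]1CC[C@@]1(C)O[C@@H]1CO | target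

Total step count: 12. Longest linear sequence: 9 steps (steps 1, 2, 3, 4, 8, 9, 10, 11, 12, from 5-iodopent-1-yne); the side-chain fragment (steps 5–7) joins at step 8.

Steps most likely to fail

Step 9. The lactone may ionize too slowly at temperatures the allylsilane survives. Ionization may also run ahead of capture, so that a free cation flips ring A, shifts hydride or loses a proton; this would erode the cis fusion and the C9 configuration. Fallback: O-alkylative instead of Lewis-acid activation. Setting out from 15, Me3OBF4 with 2,6-di-tert-butyl-4-methylpyridine in CH2Cl2 should methylate the lactone carbonyl oxygen. The resulting lactonium ion has a neutral methyl ester as leaving group, and the same backside attack of the allylsilane should give the 15,19-dimethyl diester F1 directly. Reduction of the unhindered enoate of F1 with iBu2AlH (2.1 equiv, −78 °C; the neopentyl C19 ester should react far more slowly) gives 18, where the route is rejoined.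

Step 4. Facial selectivity at C4 may be poor (only the epimer with ester cis to the alkoxide can lactonize), the base may isomerize the vinyl epoxide to a dienol, or the ester may self-condense. Fallback: the nitrile version of the ring closure (Stork epoxynitrile cyclization). Setting out from 4, alkylation of lithiated propanenitrile gives the diene nitrile F2. The same Shi epoxidation gives the (R,R)-epoxy nitrile F3. KN(SiMe3)2 in toluene closes ring A with inversion at the allylic carbon to the hydroxy nitrile F4. Aqueous HCl in MeOH converts the cis-hydroxy nitrile through the imino-lactone into 9, where the route is rejoined.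

Step 8. Transmetalation and reductive elimination may be slow at the α-branched, cis-substituted alkenyl bromide, with competing protodeboronation of the alkylborane or loss of the allylic silyl group in the basic aqueous medium. Fallback: an anhydrous Negishi sp3–sp2 coupling through an isolable iodide. Setting out from 9, hydroboration to 14 and oxidation (NaBO3) gives the primary alcohol F5. I2, PPh3 and imidazole give the iodide F6. Zinc insertion (Zn, LiCl, THF) gives the alkylzinc iodide F7, which is coupled with 13 using Pd[P(t-Bu)3]2 to give 15, where the route is rejoined.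

Further compounds
F1 | step 9 | methyl (1S,4aR,5S,8aS)-5-[(3E)-5-methoxy-3-methyl-5-oxopent-3-en-1-yl]-1,4a-dimethyl-6-methylidenedecahydronaphthalene-1-carboxylate | C=C1CC[C@H]2[C@](C)(CCC[C@]2(C)C(=O)OC)[C@H]1CC/C(C)=C/C(=O)OC
F2 | step 4 | (6E)-2,6-dimethylnona-6,8-dienenitrile (2RS) | N#CC(C)CCC/C(C)=C/C=C
F3 | step 4 | 5-[(2R,3R)-3-ethenyl-2-methyloxiran-2-yl]-2-methylpentanenitrile (2RS) | N#CC(C)CCC[C@@]1(C)O[C@@H]1C=C
F4 | step 4 | (1S,2R,3R)-2-ethenyl-3-hydroxy-1,3-dimethylcyclohexane-1-carbonitrile | C=C[C@@H]1[C@@](C)(C#N)CCC[C@@]1(C)O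
F5 | step 8 | (1S,5R,8R)-8-(2-hydroxyethyl)-1,5-dimethyl-6-oxabicyclo[3.2.1]octan-7-one | OCC[C@@H]1[C@]2(C)CCC[C@@]1(C)OC2=O
F6 | step 8 | (1S,5R,8R)-8-(2-iodoethyl)-1,5-dimethyl-6-oxabicyclo[3.2.1]octan-7-one | ICC[C@@H]1[C@]2(C)CCC[C@@]1(C)OC2=O
F7 | step 8 | {2-[(1S,5R,8R)-1,5-dimethyl-7-oxo-6-oxabicyclo[3.2.1]octan-8-yl]ethyl}zinc iodide | I[Zn]CC[C@@H]1[C@]2(C)CCC[C@@]1(C)OC2=O
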